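## Retrosynthetic overview

1. The target comes from hydrogenolysis of the deca-O-benzyl diester 17, itself made by double Steglich esterification of diol 15 (free 3-OH and 4'-OH, the latter unmasked by deallylation) with tri-O-benzylgallic acid 16.
2. The cis-(2R,3R) alcohol 14 comes from a dynamic kinetic transfer hydrogenation of the racemic flavan-3-one 13, in which C2 is labile next to the C3 carbonyl; 13 comes from dithioketal 12.
3. Compound 12 comes from a one-pot three-component annulation: C3 linchpin 8 + ring A benzylic chloride 4 (C3–C4) + ring B aldehyde 7 (C2–C3), after which the C2 alkoxide displaces the C8a fluoride (O1–C8a). Rings A and B are bought; ring C is the only ring formed.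
4. Enabling feature: C3 of ring C is a carbinol carbon bonded only to C4H2 and to C2(O1)Ar, so it is a latent carbonyl that can enter as a formyl dianion equivalent. C8a of ring A is meta to O5 and O7, so a fluoride there is displaced through a Meisenheimer ion with its charge on C4a, C6 and C8.

Key step: step 6

Assumption: step 8, modelled on the dynamic kinetic reduction of benzoin-type α-aryl-α-oxy ketones, is written for the catalyst enantiomer that gives (2R,3R)-14; the first run shows the sense of induction.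

## Route

Step 1
Reactants: 1 2,4,6-trifluorobenzaldehyde
Product: 2 2,4-bis(benzyloxy)-6-fluorobenzaldehyde
Conditions: BnOH (2.05 equiv), KOt-Bu (2.05 equiv), DMF, −20 °C → rt
Reagents that add atoms: benzyl alcohol, OCc1ccccc1
Why: Double nucleophilic aromatic substitution (SNAr) in which the formyl group activates the para fluoride and then one ortho fluoride, while the third displacement is slowed by the two alkoxy donors then on the ring (the 2,6-isomer and the tris-ether are the expected minor contaminants, to be removed by chromatography).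

Step 2
Reactants: 2 2,4-bis(benzyloxy)-6-fluorobenzaldehyde
Product: 3 [2,4-bis(benzyloxy)-6-fluorophenyl]methanol
Conditions: NaBH4, THF/MeOH, 0 °C
Reagents that add atoms: none
Why: Borohydride reduction of the aryl aldehyde, to which the aryl fluoride and the benzyl ethers are inert.

Step 3
Reactants: 3 [2,4-bis(benzyloxy)-6-fluorophenyl]methanol
Product: 4 1,5-bis(benzyloxy)-2-(chloromethyl)-3-fluorobenzene
Conditions: SOCl2, pyridine (1.1 equiv), Et2O, −10 °C; used at once without chromatography
Reagents that add atoms: thionyl chloride, O=S(Cl)Cl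
Why: Chlorodehydroxylation with pyridine-buffered thionyl chloride, the chloride being chosen over the bromide because this ortho/para-dialkoxybenzylic halide ionises easily and should be made cold and used directly.

Step 4
Reactants: 5 3,4,5-trihydroxybenzaldehyde
Product: 6 4-(allyloxy)-3,5-dihydroxybenzaldehyde
Conditions: allyl bromide (1.05 equiv), NaHCO3, NaI (cat.), DMF, 40 °C
Reagents that add atoms: allyl bromide, C=CCBr
Why: Regioselective Williamson etherification, since the 4-OH (para to the formyl group and flanked by two hydrogen-bond donors) is the most acidic phenol and the only one deprotonated by hydrogencarbonate.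

Step 5
Reactants: 6 4-(allyloxy)-3,5-dihydroxybenzaldehyde
Product: 7 4-(allyloxy)-3,5-bis(benzyloxy)benzaldehyde
Conditions: BnBr (2.3 equiv), K2CO3, DMF, rt
Reagents that add atoms: benzyl bromide, BrCc1ccccc1
Why: Williamson benzylation of the two remaining phenols, which leaves the 4'-oxygen carrying a group (allyl) orthogonal to benzyl.

Step 6
Reactants: 8 2-(trimethylsilyl)-1,3-dithiane; 4 1,5-bis(benzyloxy)-2-(chloromethyl)-3-fluorobenzene; 7 4-(allyloxy)-3,5-bis(benzyloxy)benzaldehyde
Product: 12 racemic 2-[4-(allyloxy)-3,5-bis(benzyloxy)phenyl]-5,7-bis(benzyloxy)spiro[chromane-3,2'-[1,3]dithiane], via lithiated silyldithiane 9 (not isolated), via benzylated silyldithiane 10 (not isolated), via caesium alkoxide 11 (not isolated)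
Conditions: 8 (1.1 equiv), n-BuLi (1.0 equiv), THF, −30 °C; 4 (0.95 equiv), −78 → 0 °C; then 7 (1.0 equiv), dry CsF (3 equiv), 18-crown-6 (0.2 equiv), DMPU, 25 → 70 °C; one pot
Reagents that add atoms: none
Why: Proposed new method: anion 9 is C-benzylated by chloride 4 (C3–C4); fluoride then attacks silicon in 10, the dithianyl nucleophile adds to the non-enolisable aldehyde 7 (C2–C3) to give alkoxide 11, and O1 of 11 displaces the C8a fluoride of ring A by addition–elimination (O1–C8a), the fluoride set free re-entering as desilylating agent. The closest known reaction types are the alkylation of 2-lithio-2-silyl-1,3-dithianes, the fluoride-promoted addition of 2-silyl-1,3-dithianes to aldehydes and chroman closure by intramolecular SNAr of an alkoxide on a fluoroarene; their merger into a one-pot three-component annulation is what is new. Ring C closes in a 6-exo-trig addition–elimination at C8a, helped by the gem-dithio (Thorpe–Ingold) effect at C3 and by O5 and O7 standing meta to C8a, so that the Meisenheimer charge falls on C4a, C6 and C8 and not on oxygen-bearing carbons. The one new stereocentre, C2, is formed as a racemate on purpose, because it lies next to the future C3 ketone and is corrected in step 8. The step needs chemoselectivity: no alkyllithium may be left to metalate ring A at C8, which the slight excess of 8 over n-BuLi secures; the alkoxide has only one fluoride to attack, because 4 carries a single fluorine; and the reversible carbonyl addition is drained by the irreversible ring closure.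

Step 7
Reactants: 12 racemic 2-[4-(allyloxy)-3,5-bis(benzyloxy)phenyl]-5,7-bis(benzyloxy)spiro[chromane-3,2'-[1,3]dithiane]
Product: 13 racemic 2-[4-(allyloxy)-3,5-bis(benzyloxy)phenyl]-5,7-bis(benzyloxy)chroman-3-one
Conditions: MeI (excess), CaCO3, MeCN/H2O (9:1), 45 °C, argon
Reagents that add atoms: water, O
Why: Alkylative dethioketalisation, in which S-methylation makes sulfonium leaving groups and water captures the thionium ion to give the ketone under buffered conditions that spare the allyl and benzyl ethers; C2 stays racemic, which is harmless here.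

Step 8
Reactants: 13 racemic 2-[4-(allyloxy)-3,5-bis(benzyloxy)phenyl]-5,7-bis(benzyloxy)chroman-3-one
Product: 14 (2R,3R)-2-[4-(allyloxy)-3,5-bis(benzyloxy)phenyl]-5,7-bis(benzyloxy)chroman-3-ol
Conditions: RuCl(TsDPEN)(p-cymene) (2 mol%, the enantiomer that delivers the (2R,3R) alcohol), HCO2H/Et3N (5:2), DMF, 30 °C, argon
Reagents that add atoms: none
Why: Noyori–Ikariya asymmetric transfer hydrogenation under dynamic kinetic resolution: C2 (α to the ketone, benzylic and oxygen-substituted) should racemise through the enol faster than the ketone is reduced, and the catalyst should reduce one C2 epimer from the face anti to the C2 aryl group, which sets C3 as R and fixes C2 as R in the cis relation.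

Step 9
Reactants: 14 (2R,3R)-2-[4-(allyloxy)-3,5-bis(benzyloxy)phenyl]-5,7-bis(benzyloxy)chroman-3-ol
Product: 15 (2R,3R)-2-[3,5-bis(benzyloxy)-4-hydroxyphenyl]-5,7-bis(benzyloxy)chroman-3-ol
Conditions: Pd(PPh3)4 (5 mol%), morpholine (5 equiv), THF, rt
Reagents that add atoms: none
Why: Tsuji–Trost-type deallylation in which zerovalent palladium ionises the aryl allyl ether and morpholine traps the allyl fragment, under neutral conditions that leave the benzyl ethers, the secondary alcohol and both stereocentres untouched.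

Step 10
Reactants: 15 (2R,3R)-2-[3,5-bis(benzyloxy)-4-hydroxyphenyl]-5,7-bis(benzyloxy)chroman-3-ol; 16 3,4,5-tris(benzyloxy)benzoic acid
Product: 17 (2R,3R)-5,7-bis(benzyloxy)-2-{3,5-bis(benzyloxy)-4-[3,4,5-tris(benzyloxy)benzoyloxy]phenyl}chroman-3-yl 3,4,5-tris(benzyloxy)benzoate
Conditions: 16 (2.6 equiv), EDC·HCl (3 equiv), DMAP (1 equiv), CH2Cl2, 0 °C → rt
Reagents that add atoms: none
Why: Steglich esterification, which acylates both the hindered 4'-phenol and the axial 3-OH (the only free hydroxyls) at a temperature too low for base-induced opening of ring C.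

Step 11
Reactants: 17 (2R,3R)-5,7-bis(benzyloxy)-2-{3,5-bis(benzyloxy)-4-[3,4,5-tris(benzyloxy)benzoyloxy]phenyl}chroman-3-yl 3,4,5-tris(benzyloxy)benzoate
Product: 18 epigallocatechin 3,4'-di-O-gallate
Conditions: H2 (1 atm), Pd(OH)2/C, THF/MeOH (1:1), rt; filtration under argon
Reagents that add atoms: none
Why: Hydrogenolysis of all ten benzyl ethers under neutral conditions, which should leave both gallate esters in place and C2 and C3 unchanged.

## Compound list

1 | 2,4,6-trifluorobenzaldehyde | O=Cc1c(F)cc(F)cc1F | starting material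
2 | 2,4-bis(benzyloxy)-6-fluorobenzaldehyde | O=Cc1c(F)cc(OCc2ccccc2)cc1OCc1ccccc1 | intermediate
3 | [2,4-bis(benzyloxy)-6-fluorophenyl]methanol | OCc1c(F)cc(OCc2ccccc2)cc1OCc1ccccc1 | intermediate
4 | 1,5-bis(benzyloxy)-2-(chloromethyl)-3-fluorobenzene | ClCc1c(F)cc(OCc2ccccc2)cc1OCc1ccccc1 | intermediate
5 | 3,4,5-trihydroxybenzaldehyde | O=Cc1cc(O)c(O)c(O)c1 | starting material
6 | 4-(allyloxy)-3,5-dihydroxybenzaldehyde | O=Cc1cc(O)c(OCC=C)c(O)c1 | intermediate
7 | 4-(allyloxy)-3,5-bis(benzyloxy)benzaldehyde | O=Cc1cc(OCc2ccccc2)c(OCC=C)c(OCc2ccccc2)c1 | intermediate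
8 | 2-(trimethylsilyl)-1,3-dithiane | C[Si](C)(C)C1SCCCS1 | starting material
9 | 2-lithio-2-(trimethylsilyl)-1,3-dithiane | [Li]C1([Si](C)(C)C)SCCCS1 | intermediate (not isolated)
10 | 2-[2,4-bis(benzyloxy)-6-fluorobenzyl]-2-(trimethylsilyl)-1,3-dithiane | C[Si](C)(C)C1(Cc2c(F)cc(OCc3ccccc3)cc2OCc2ccccc2)SCCCS1 | intermediate (not isolated)
11 | caesium [4-(allyloxy)-3,5-bis(benzyloxy)phenyl]{2-[2,4-bis(benzyloxy)-6-fluorobenzyl]-1,3-dithian-2-yl}methanolate (racemic) | [Cs+].[O-]C(c1cc(OCc2ccccc2)c(OCC=C)c(OCc2ccccc2)c1)C1(Cc2c(F)cc(OCc3ccccc3)cc2OCc2ccccc2)SCCCS1 | intermediate (not isolated)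
12 | racemic 2-[4-(allyloxy)-3,5-bis(benzyloxy)phenyl]-5,7-bis(benzyloxy)spiro[chromane-3,2'-[1,3]dithiane] | C=CCOc1c(OCc2ccccc2)cc(C2Oc3cc(OCc4ccccc4)cc(OCc4ccccc4)c3CC23SCCCS3)cc1OCc1ccccc1 | intermediate
13 | racemic 2-[4-(allyloxy)-3,5-bis(benzyloxy)phenyl]-5,7-bis(benzyloxy)chroman-3-one | C=CCOc1c(OCc2ccccc2)cc(C2Oc3cc(OCc4ccccc4)cc(OCc4ccccc4)c3CC2=O)cc1OCc1ccccc1 | intermediate
14 | (2R,3R)-2-[4-(allyloxy)-3,5-bis(benzyloxy)phenyl]-5,7-bis(benzyloxy)chroman-3-ol | C=CCOc1c(OCc2ccccc2)cc([C@H]2Oc3cc(OCc4ccccc4)cc(OCc4ccccc4)c3C[C@H]2O)cc1OCc1ccccc1 | intermediate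
15 | (2R,3R)-2-[3,5-bis(benzyloxy)-4-hydroxyphenyl]-5,7-bis(benzyloxy)chroman-3-ol | Oc1c(OCc2ccccc2)cc([C@H]2Oc3cc(OCc4ccccc4)cc(OCc4ccccc4)c3C[C@H]2O)cc1OCc1ccccc1 | intermediate
16 | 3,4,5-tris(benzyloxy)benzoic acid | OC(=O)c1cc(OCc2ccccc2)c(OCc2ccccc2)c(OCc2ccccc2)c1 | starting material
17 | (2R,3R)-5,7-bis(benzyloxy)-2-{3,5-bis(benzyloxy)-4-[3,4,5-tris(benzyloxy)benzoyloxy]phenyl}chroman-3-yl 3,4,5-tris(benzyloxy)benzoate | O=C(Oc1c(OCc2ccccc2)cc([C@H]2Oc3cc(OCc4ccccc4)cc(OCc4ccccc4)c3C[C@H]2OC(=O)c2cc(OCc3ccccc3)c(OCc3ccccc3)c(OCc3ccccc3)c2)cc1OCc1ccccc1)c1cc(OCc2ccccc2)c(OCc2ccccc2)c(OCc2ccccc2)c1 | intermediate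
18 | epigallocatechin 3,4'-di-O-gallate, (2R,3R) | O=C(Oc1c(O)cc([C@H]2Oc3cc(O)cc(O)c3C[C@H]2OC(=O)c2cc(O)c(O)c(O)c2)cc1O)c1cc(O)c(O)c(O)c1 | target

## Step count and risks

Total steps: 11. Longest linear sequence: 9 (steps 1, 2, 3, 6, 7, 8, 9, 10, 11).

**Step 6.** The fluoride-triggered dithianyl transfer may be outrun by protodesilylation of 10, or the carbonyl addition may revert before ring C closes. The fallback uses only known reaction types; it sets out from 7 and 4 and comes back at 12. Aldehyde 7 is added to 2-lithio-1,3-dithiane (1,3-dithiane, n-BuLi, THF, −78 °C) to give [4-(allyloxy)-3,5-bis(benzyloxy)phenyl](1,3-dithian-2-yl)methanol F1. MnO2 in CH2Cl2 oxidises this benzylic alcohol to [4-(allyloxy)-3,5-bis(benzyloxy)phenyl](1,3-dithian-2-yl)methanone F2. The stabilised anion of F2 (NaH, DMF, 0 °C) is C-benzylated by chloride 4 to [4-(allyloxy)-3,5-bis(benzyloxy)phenyl]{2-[2,4-bis(benzyloxy)-6-fluorobenzyl]-1,3-dithian-2-yl}methanone F3. NaBH4 reduces F3 to the racemic carbinol [4-(allyloxy)-3,5-bis(benzyloxy)phenyl]{2-[2,4-bis(benzyloxy)-6-fluorobenzyl]-1,3-dithian-2-yl}methanol F4, and KHMDS in THF/DMPU at 65 °C closes ring C by intramolecular SNAr to give 12.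

**Step 8.** The catalyst may discriminate poorly between the two interconverting C2 epimers, or racemisation may be slower than reduction, so that the dynamic regime is lost. The fallback sets out from 13 and comes back at 14. LiBH(s-Bu)3 in THF at −78 °C should deliver hydride anti to the C2 aryl group and give the racemic cis alcohol rac-(2R*,3R*)-2-[4-(allyloxy)-3,5-bis(benzyloxy)phenyl]-5,7-bis(benzyloxy)chroman-3-ol F5. Esterification with (S)-2-methoxy-2-phenylacetic acid (DCC, DMAP, CH2Cl2) gives two diastereomeric esters, from which (2R,3R)-2-[4-(allyloxy)-3,5-bis(benzyloxy)phenyl]-5,7-bis(benzyloxy)chroman-3-yl (S)-2-methoxy-2-phenylacetate F6 is separated by chromatography or crystallisation. Methanolysis (K2CO3, MeOH/THF, rt) returns 14.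

**Step 7.** S-Alkylation at the hindered spiro dithioketal may be sluggish, with slow loss of the enolisable, air-sensitive ketone during prolonged heating. The fallback sets out from 12 and comes back at 13; it replaces alkylative activation by a change of oxidation level at sulfur. NaIO4 (THF/MeOH/H2O, 0 °C) gives the mono-S-oxide 2-[4-(allyloxy)-3,5-bis(benzyloxy)phenyl]-5,7-bis(benzyloxy)spiro[chromane-3,2'-[1,3]dithiane] 1'-oxide F7 as a diastereomer mixture. Dilute HCl in MeCN/H2O at rt then hydrolyses F7 through the thionium ion to 13.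

## Further compounds

F1 | step 6 | [4-(allyloxy)-3,5-bis(benzyloxy)phenyl](1,3-dithian-2-yl)methanol (racemic) | OC(c1cc(OCc2ccccc2)c(OCC=C)c(OCc2ccccc2)c1)C1SCCCS1
F2 | step 6 | [4-(allyloxy)-3,5-bis(benzyloxy)phenyl](1,3-dithian-2-yl)methanone | O=C(c1cc(OCc2ccccc2)c(OCC=C)c(OCc2ccccc2)c1)C1SCCCS1
F3 | step 6 | [4-(allyloxy)-3,5-bis(benzyloxy)phenyl]{2-[2,4-bis(benzyloxy)-6-fluorobenzyl]-1,3-dithian-2-yl}methanone | O=C(c1cc(OCc2ccccc2)c(OCC=C)c(OCc2ccccc2)c1)C1(Cc2c(F)cc(OCc3ccccc3)cc2OCc2ccccc2)SCCCS1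
F4 | step 6 | [4-(allyloxy)-3,5-bis(benzyloxy)phenyl]{2-[2,4-bis(benzyloxy)-6-fluorobenzyl]-1,3-dithian-2-yl}methanol (racemic) | OC(c1cc(OCc2ccccc2)c(OCC=C)c(OCc2ccccc2)c1)C1(Cc2c(F)cc(OCc3ccccc3)cc2OCc2ccccc2)SCCCS1
F5 | step 8 | rac-(2R*,3R*)-2-[4-(allyloxy)-3,5-bis(benzyloxy)phenyl]-5,7-bis(benzyloxy)chroman-3-ol (racemate, one enantiomer drawn) | C=CCOc1c(OCc2ccccc2)cc([C@H]2Oc3cc(OCc4ccccc4)cc(OCc4ccccc4)c3C[C@H]2O)cc1OCc1ccccc1
F6 | step 8 | (2R,3R)-2-[4-(allyloxy)-3,5-bis(benzyloxy)phenyl]-5,7-bis(benzyloxy)chroman-3-yl (S)-2-methoxy-2-phenylacetate | C=CCOc1c(OCc2ccccc2)cc([C@H]2Oc3cc(OCc4ccccc4)cc(OCc4ccccc4)c3C[C@H]2OC(=O)[C@@H](OC)c2ccccc2)cc1OCc1ccccc1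
F7 | step 7 | 2-[4-(allyloxy)-3,5-bis(benzyloxy)phenyl]-5,7-bis(benzyloxy)spiro[chromane-3,2'-[1,3]dithiane] 1'-oxide (diastereomer mixture) | C=CCOc1c(OCc2ccccc2)cc(C2Oc3cc(OCc4ccccc4)cc(OCc4ccccc4)c3CC23SCCCS3=O)cc1OCc1ccccc1
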